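# Proposed total synthesis of Guajadial D

Locants follow the spiro name of the target, (2S,4S,4a'R,5'R,8'S)-5,7-dihydroxy-5'-methyl-4-phenyl-8'-(propan-2-yl)-spiro[chromane-2,2'-naphthalene]-6,8-dicarbaldehyde with a C1'=C8a' double bond. O1, C2 (spiro), C3, C4 (CHPh), C4a–C8a belong to the chroman (rings C and D). C1' (=CH), C3', C4', C4a' (ring-fusion CH), C5' (CHMe), C8' (CH-iPr) and C8a' (sp2) belong to the octalin (rings B and A).

## The problem

Guajadial D joins four rings. Ring A is a cyclohexane carrying methyl and isopropyl, ring B is a cyclohexene fused to it through one sp3 carbon (C4a') and one sp2 carbon (C8a'), ring C is a dihydropyran attached to ring B through the spiro carbon C2 alone, and ring D is a fully substituted phloroglucinol with two formyl groups.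

There are five stereocentres: C5' (R), C8' (S), C4a' (R), C2 (S) and C4 (S). The hydrogen at C4a' is cis to H5' and trans to H8'. Because C8a' is trigonal, ring B must leave C4a' equatorially on ring A, and this pushes methyl and isopropyl into axial positions. That is not the arrangement equilibration would give, so C4a' has to be set under reagent control and kept away from conditions that enolise through it.

Once set, C4a' locks the half-chair of ring B and can direct the spiro centre, where oxygen lies on the ring B face opposite to H4a'. The benzylic centre C4 is too remote and needs its own control element; phenyl is cis to C3' across ring C.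

The ring oxygen sits on a tertiary allylic carbon and is ionisable by acid, the more so once ring D carries formyl groups. The aldehydes exclude hydride and organometallic reagents, and the free phenols are acidic, so ring D must be completed last.

The enabling feature is that O1–C2 and C4–C4a are the two bonds a phenol and an unsaturated aldehyde form in a 2H-chromene synthesis, and C2 is allylic to C1'=C8a'. C2 is therefore the β-carbon of a 2,4-dienal that the ring B enone gives by a two-carbon extension.

## Retrosynthesis

**Ring D functional groups (17 ⇒ 16 ⇒ 15).** The two O–CH3 bonds and the two aryl–CHO bonds are cut first. Dimethyl ether 15 has no aldehyde and no acidic phenol, so it tolerates the hydride-based step before it. Ring D of 15 has only two free positions, so the formylation has no regiochemical question. The forward steps must formylate twice and demethylate without ionising the tertiary allylic ether.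

**Benzylic C4–phenyl bond (15 ⇒ 13 + 14).** Cutting here leaves spiro 2H-chromene 13 and bromobenzene 14, and uses the styrene-type C3=C4 bond that a chromene synthesis leaves behind. Carrying a preformed diarylmethine through the synthesis would require a chiral, non-commercial aryl fragment. A Heck-type arylation would place the aryl group on C3, whereas copper hydride places the metal at the benzylic carbon. The forward reaction must select the alkene face by catalyst control, since both substituents on C2 are ring B carbons and offer little bias.

**Ring C (13 ⇒ 10 + 11, through 12).** O1–C2 and C4–C4a are cut together. This removes ring C and the spiro centre in one move and leads to commercial 3,5-dimethoxyphenol 11 and bicyclic dienal 10. The alternative of closing only O1–C2 onto a preformed carbon chain would require the chain and its benzylic centre to be built first. The forward reaction must add the phenol ortho carbon to the aldehyde, pass through ortho-quinone methide 12, and close it with oxygen on the correct face of ring B.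

**Two-carbon extension (10 ⇒ 9 ⇒ 8).** The exocyclic C=C bond is cut back to enone 8 by way of nitrile 9. A nitrile is preferred to an ester because one partial reduction gives the aldehyde directly. The β-carbon of 8 is fully substituted, so only 1,2-olefination is possible.

**Ring A and the ring B double bond (8 ⇒ 6, via 7 ⇒ 5 ⇒ 4).** The C1'=C8a' bond of 8 is traced to saturated ketone 6, the isopropyl group to the isopropenyl group of 5, and the C8'–C8a' bond to an ene closure of monocyclic enone 4. The neighbouring cut, annulating ring B onto a menthone-type ketone, would create C4a' by enolate chemistry next to a carbonyl and deliver the more stable, wrong epimer. The ene closure instead creates C8' under chair control from the two existing centres. The fusion hydrogen it installs at C8a' is sacrificial and is removed when the enone is regenerated.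

**Ring B (4 ⇒ 3 ⇒ 1 + 2).** The cyclohexenone is opened by retro-aldol to keto aldehyde 3 and then by retro-Michael to (R)-citronellal 1 and methyl vinyl ketone 2. C5' comes from the chiral pool and C4a' is set next to it by an enamine catalyst, independently of what is thermodynamically preferred.

## Roads not taken

**Alternative 1:** Chromanyl cation cascade. The cut removes O1–C2, C2–C1' and C8'–C8a' at once and leads to open-chain hydroxy ketone A1, which carries the diarylmethine, an ethynyl branch and a prenyl-type terminus. In the forward direction SnCl4 would close the hemiketal to an oxocarbenium ion, the terminal alkyne carbon would attack it, the resulting ring B vinyl cation would be captured by the alkene, and chloride would cap the tertiary cation to give chloride A2.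
- Merits: three rings, the spiro centre and the C1'=C8a' alkene arise in one operation, and the benzylic centre is already present in A1, so no late hydroarylation is needed. In convergence and in the handling of C4 this road is better than the chosen one.
- Weak points: the 6-endo attack of a terminal alkyne generates a bent cyclohexenyl cation, so 5-exo attack through the internal carbon is a serious competitor. C2 and C8' must both be set irreversibly in one cationic event, guided only by remote centres. The tertiary chloride of A2 needs a separate reduction. A1 needs a propargylic stereocentre next to the methyl-bearing one and is long to make. The electron-rich diarylmethine and the product's allylic ether are both exposed to SnCl4.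
- Comparison: the chosen plan forms fewer bonds in its key step, but it uses a reaction class with direct precedent and a spiro centre that can be corrected by equilibration.

**Alternative 2:** Alkylative dearomatisation. The cut is C2–C3, with ring B traced back to a phenol. The precursor is tetralin catechol mono-aryl ether mesylate A3. Cs2CO3 would form the phenolate, whose aryloxy-bearing ortho carbon displaces the primary mesylate and gives spiro cyclohexa-2,4-dienone A4.
- Merits: the precursors are aromatic and easy to assemble, the benzylic centre is set in an open-chain arm, and the spiro carbon is made by a dependable intramolecular SN2 in which O-alkylation cannot compete because it would need a medium ring. In not needing a late hydroarylation this road is again ahead of the chosen plan.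
- Weak points: 6,6-disubstituted cyclohexa-2,4-dienones dimerise readily. The spiro configuration depends on 1,3-induction from C4 alone. Most seriously, A4 still has a ketone at C1', a diene in the wrong place and no stereocentre at C4a'. Removing the carbonyl, moving the unsaturation and installing the less stable fusion hydrogen face-selectively on a tetrasubstituted alkene would take several steps of uncertain selectivity.
- Comparison: the chosen plan fixes C4a' first by catalyst control and its key step delivers ring B in its final oxidation state.

**Alternative 3:** Selenoetherification and selenoxide elimination. The cut is O1–C2 alone, with the alkene moved to C1'=C2 in cis-fused octalin phenol A5. N-(Phenylseleno)phthalimide with camphorsulfonic acid would form the seleniranium ion, the phenol would open it at the tertiary carbon, and H2O2 would eliminate the selenoxide toward the fusion hydrogen to give di-O-methyl ether A6, which is identical with 16 of the present route.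
- Merits: the endgame is a single demethylation against three steps here, the benzylic centre and ring D are complete before the key step, and the elimination is regiospecific because the selenoxide has only one β-hydrogen. The stereochemical logic is coherent, since anti addition puts selenium and the cis fusion hydrogen on the same face when oxygen enters on the required one.
- Weak points: the phenol of A5 is flanked by formyl groups and is a poor nucleophile. H2O2 threatens the electron-rich hydroxy- and alkoxybenzaldehyde units by Dakin-type oxidation. The face of seleniranium formation decides C2 irreversibly. A5 needs an extra stereocentre, a regiodefined alkene and a C–C bond to a chiral diarylethyl arm, which makes its synthesis at least as long as the front half of the chosen route.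
- Comparison: against the shorter endgame, the chosen plan sets commercial aryl partners, a reversible ring closure, and no peroxide in the presence of aldehydes.

Key step: step 8

## Route

Assumption: the antipodes of the chiral catalysts named in steps 1 and 9 are those predicted by the accepted facial models of their reaction classes. If a trial shows the opposite sense, the mirror-image catalyst is used and nothing else changes.

Step 1
Reactants: 1 (R)-citronellal; 2 methyl vinyl ketone
Product: 3 (2R,3R)-3,7-dimethyl-2-(3-oxobutyl)oct-6-enal
Conditions: (R)-α,α-diphenylprolinol trimethylsilyl ether (5 mol %), ethyl 3,4-dihydroxybenzoate (20 mol %), neat, 4 °C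
Reagents that add atoms: none
Why: Enamine-catalysed Michael addition; the E-enamine of 1 is attacked by 2 on the face remote from the diphenyl(silyloxy)methyl group, which with the (R)-catalyst should give the (2R) centre, while the catechol activates the enone by hydrogen bonding. The (3R) centre of citronellal is not touched.

Step 2
Reactants: 3 (2R,3R)-3,7-dimethyl-2-(3-oxobutyl)oct-6-enal
Product: 4 (4R)-4-[(2R)-6-methylhept-5-en-2-yl]cyclohex-2-en-1-one
Conditions: LiOH (0.1 equiv), i-PrOH, rt
Reagents that add atoms: none
Why: Intramolecular aldol condensation of the methyl ketone onto the aldehyde, the only closure that gives a six-membered ring. Mild hydroxide is chosen so that the γ-stereocentre of the new enone is not enolised.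

Step 3
Reactants: 4 (4R)-4-[(2R)-6-methylhept-5-en-2-yl]cyclohex-2-en-1-one
Product: 5 (4aR,5R,8R,8aR)-5-methyl-8-(prop-1-en-2-yl)octahydronaphthalen-2(1H)-one (cis-fused)
Conditions: Me2AlCl (1.5 equiv), CH2Cl2, −78 → 0 °C; then aq. HCl
Reagents that add atoms: none
Why: Lewis acid-promoted intramolecular ene reaction with the enone as enophile; the trisubstituted alkene bonds to the β-carbon and an allylic methyl hydrogen passes to the α-carbon. Axial attack in a cis-decalin-like chair–chair transition state with the methyl group and the developing isopropenyl group both equatorial should set C8 trans to the methyl group and give the cis ring fusion.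

Step 4
Reactants: 5 (4aR,5R,8R,8aR)-5-methyl-8-(prop-1-en-2-yl)octahydronaphthalen-2(1H)-one
Product: 6 (4aR,5R,8S,8aS)-5-methyl-8-(propan-2-yl)octahydronaphthalen-2(1H)-one
Conditions: H2 (1 atm), RhCl(PPh3)3 (3 mol %), PhH–EtOH, rt
Reagents that add atoms: none
Why: Homogeneous hydrogenation of the 1,1-disubstituted alkene; this catalyst does not migrate the double bond, so the adjacent stereocentre keeps its configuration (the descriptor changes only through the priority rules), and the ketone is inert.

Step 5
Reactants: 6 (4aR,5R,8S,8aS)-5-methyl-8-(propan-2-yl)octahydronaphthalen-2(1H)-one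
Product: 8 (4aR,5R,8S)-5-methyl-8-(propan-2-yl)-4,4a,5,6,7,8-hexahydronaphthalen-2(3H)-one, via trimethylsilyl enol ether 7 (not isolated)
Conditions: Me3SiOTf, Et3N, CH2Cl2, 0 °C → rt; then Pd(OAc)2 (1.05 equiv), MeCN, rt
Reagents that add atoms: none
Why: Saegusa–Ito oxidation; equilibrating silylation of a cis-fused 2-decalone should favour the enol ether directed toward the ring fusion (the preference known from cis-fused 3-keto steroids). The palladium enolate formed from 7 can then lose only the ring-fusion hydrogen by β-hydride elimination, which removes the sacrificial centre, leaves the other three untouched and reduces the metal to zerovalent palladium.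

Step 6
Reactants: 8 (4aR,5R,8S)-5-methyl-8-(propan-2-yl)-4,4a,5,6,7,8-hexahydronaphthalen-2(3H)-one
Product: 9 2-[(4aR,5R,8S)-5-methyl-8-(propan-2-yl)-4,4a,5,6,7,8-hexahydronaphthalen-2(3H)-ylidene]acetonitrile (E/Z mixture)
Conditions: (EtO)2P(O)CH2CN, NaH, THF, 0 → 50 °C
Reagents that add atoms: diethyl cyanomethylphosphonate, CCOP(=O)(CC#N)OCC
Why: Horner–Wadsworth–Emmons olefination of a conjugated ketone; the phosphonate carbanion can only add 1,2 because the β-carbon of 8 is fully substituted, and it is too weak a base to enolise the enone through H4a. The geometry of the new double bond is of no consequence.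

Step 7
Reactants: 9 2-[(4aR,5R,8S)-5-methyl-8-(propan-2-yl)-4,4a,5,6,7,8-hexahydronaphthalen-2(3H)-ylidene]acetonitrile
Product: 10 2-[(4aR,5R,8S)-5-methyl-8-(propan-2-yl)-4,4a,5,6,7,8-hexahydronaphthalen-2(3H)-ylidene]acetaldehyde (E/Z mixture)
Conditions: i-Bu2AlH (1.2 equiv), PhMe, −78 °C; then 1 M HCl, 0 °C
Reagents that add atoms: water, O
Why: Partial reduction of the conjugated nitrile by i-Bu2AlH stops at the N-aluminio aldimine, which is hydrolysed to the aldehyde on cold acidic work-up. No stereocentre is involved.

Step 8
Reactants: 10 2-[(4aR,5R,8S)-5-methyl-8-(propan-2-yl)-4,4a,5,6,7,8-hexahydronaphthalen-2(3H)-ylidene]acetaldehyde; 11 3,5-dimethoxyphenol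
Product: 13 (2S,4a'R,5'R,8'S)-5,7-dimethoxy-5'-methyl-8'-(propan-2-yl)-4',4a',5',6',7',8'-hexahydro-3'H-spiro[chromene-2,2'-naphthalene], via ortho-quinone methide 12 (not isolated)
Conditions: ethylenediammonium diacetate (20 mol %), 11 (2 equiv), PhMe, 110 °C
Reagents that add atoms: none
Why: This is a formal [3+3] chromene annulation (Knoevenagel-type condensation followed by oxa-6π electrocyclisation), the reaction class by which 2,2-disubstituted 2H-chromenes are made from phenols and citral-type enals. The ammonium carboxylate turns the aldehyde of 10 into an iminium ion that is attacked by an ortho carbon of 11; loss of the amine gives ortho-quinone methide 12, whose O=C–C=C–C=C unit closes thermally and disrotatorily to form O1–C2 and restore the aromatic ring. Ring C is therefore closed by a 6π electrocyclic process, the aryl C–C bond having been made in the condensation. The one new stereocentre, spiro C2, is controlled by C4a': its hydrogen is pseudoaxial in the only half-chair ring B can adopt, and oxygen should bond along the pseudoaxial direction on the opposite face, which is the (2S) arrangement. That arrangement is also expected to be the more stable one (pseudoaxial allylic C–O, pseudoequatorial carbon branch), and since the closure is thermally reversible, continued heating after 10 is consumed should enrich it. Either geometry of 10 serves, because the exocyclic double bond of 12 only decides which helical sense of closure leads to which epimer. Only 1,2-addition is possible because the β- and δ-carbons of 10 are fully substituted; only ortho attack can go on to 12 and 13, since a para adduct cannot cyclise and reverts; and the two ortho positions of 11 are equivalent. Excess 11 keeps the condensation fast, because until 10 is consumed its iminium ion can enolise through H4a'.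

Step 9
Reactants: 13 (2S,4a'R,5'R,8'S)-5,7-dimethoxy-5'-methyl-8'-(propan-2-yl)-4',4a',5',6',7',8'-hexahydro-3'H-spiro[chromene-2,2'-naphthalene]; 14 bromobenzene
Product: 15 (2S,4S,4a'R,5'R,8'S)-5,7-dimethoxy-5'-methyl-4-phenyl-8'-(propan-2-yl)-3',4',4a',5',6',7',8'-heptahydrospiro[chromane-2,2'-naphthalene]
Conditions: Cu(OAc)2 (5 mol %), (S)-DTBM-SEGPHOS, Pd(OAc)2 (3 mol %), BrettPhos, NaOSiMe3, Ph2MeSiH, THF, 45 °C
Reagents that add atoms: none
Why: Copper hydride/palladium dual-catalysed Markovnikov hydroarylation of a β-substituted vinylarene; syn-hydrocupration places copper at the benzylic carbon, and stereospecific transmetalation to the arylpalladium bromide formed from 14 is followed by reductive elimination. The chiral ligand on copper is expected to choose the alkene face and so set (4S), phenyl cis to C3', because the two ring B carbons on C2 offer little substrate bias; the isolated trisubstituted alkene is not a substrate for CuH.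

Step 10
Reactants: 15 (2S,4S,4a'R,5'R,8'S)-5,7-dimethoxy-5'-methyl-4-phenyl-8'-(propan-2-yl)-3',4',4a',5',6',7',8'-heptahydrospiro[chromane-2,2'-naphthalene]
Product: 16 (2S,4S,4a'R,5'R,8'S)-5,7-dimethoxy-5'-methyl-4-phenyl-8'-(propan-2-yl)-3',4',4a',5',6',7',8'-heptahydrospiro[chromane-2,2'-naphthalene]-6,8-dicarbaldehyde
Conditions: Cl2CHOMe (6 equiv), TiCl4 (6 equiv), CH2Cl2, −78 → 0 °C; then H2O
Reagents that add atoms: dichloromethyl methyl ether, COC(Cl)Cl; water, O
Why: Rieche formylation; the chloromethoxycarbenium ion attacks C6 and C8, the only free positions of the phloroglucinol triether ring and far more nucleophilic than the phenyl group or the alkene, and the α-chloro ethers are hydrolysed on work-up. Excess reagent drives the second formylation of the deactivated monoaldehyde, and the low temperature is meant to spare the tertiary allylic ether.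

Step 11
Reactants: 16 (2S,4S,4a'R,5'R,8'S)-5,7-dimethoxy-5'-methyl-4-phenyl-8'-(propan-2-yl)-3',4',4a',5',6',7',8'-heptahydrospiro[chromane-2,2'-naphthalene]-6,8-dicarbaldehyde
Product: 17 Guajadial D
Conditions: BCl3 (5 equiv), CH2Cl2, −78 → 0 °C; then aq. NaHCO3
Reagents that add atoms: none
Why: Chelation-assisted aryl methyl ether cleavage; boron bridges a formyl oxygen and the neighbouring methoxy oxygen and chloride removes the methyl group by SN2, and both methoxy groups are ortho to a formyl group. Tertiary allylic aryl ethers of the 2,2-dimethylchromene type are known to survive these conditions at low temperature, which is the basis for expecting O1–C2 to hold.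

## Compound list

1 | (R)-citronellal, (3R)-3,7-dimethyloct-6-enal | CC(C)=CCC[C@@H](C)CC=O | starting material
2 | methyl vinyl ketone (but-3-en-2-one) | CC(=O)C=C | starting material
3 | (2R,3R)-3,7-dimethyl-2-(3-oxobutyl)oct-6-enal | CC(C)=CCC[C@@H](C)[C@H](C=O)CCC(C)=O | intermediate
4 | (4R)-4-[(2R)-6-methylhept-5-en-2-yl]cyclohex-2-en-1-one | CC(C)=CCC[C@@H](C)[C@H]1CCC(=O)C=C1 | intermediate
5 | (4aR,5R,8R,8aR)-5-methyl-8-(prop-1-en-2-yl)octahydronaphthalen-2(1H)-one, cis-fused | CC(=C)[C@@H]1CC[C@@H](C)[C@H]2CCC(=O)C[C@@H]12 | intermediate
6 | (4aR,5R,8S,8aS)-5-methyl-8-(propan-2-yl)octahydronaphthalen-2(1H)-one, cis-fused | CC(C)[C@@H]1CC[C@@H](C)[C@H]2CCC(=O)C[C@@H]12 | intermediate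
7 | trimethylsilyl enol ether of 6 with the C1=C2 double bond toward the ring fusion, trimethyl{[(4aR,5R,8S,8aS)-5-methyl-8-(propan-2-yl)-3,4,4a,5,6,7,8,8a-octahydronaphthalen-2-yl]oxy}silane | CC(C)[C@@H]1CC[C@@H](C)[C@H]2CCC(O[Si](C)(C)C)=C[C@@H]12 | intermediate (not isolated)
8 | (4aR,5R,8S)-5-methyl-8-(propan-2-yl)-4,4a,5,6,7,8-hexahydronaphthalen-2(3H)-one | CC(C)[C@@H]1CC[C@@H](C)[C@H]2CCC(=O)C=C12 | intermediate
9 | 2-[(4aR,5R,8S)-5-methyl-8-(propan-2-yl)-4,4a,5,6,7,8-hexahydronaphthalen-2(3H)-ylidene]acetonitrile (E isomer drawn, used as E/Z mixture) | CC(C)[C@@H]1CC[C@@H](C)[C@H]2CC/C(=C\C#N)C=C12 | intermediate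
10 | 2-[(4aR,5R,8S)-5-methyl-8-(propan-2-yl)-4,4a,5,6,7,8-hexahydronaphthalen-2(3H)-ylidene]acetaldehyde (E isomer drawn, used as E/Z mixture) | CC(C)[C@@H]1CC[C@@H](C)[C@H]2CC/C(=C\C=O)C=C12 | intermediate
11 | 3,5-dimethoxyphenol | COc1cc(O)cc(OC)c1 | starting material
12 | ortho-quinone methide, 3,5-dimethoxy-6-{2-[(4aR,5R,8S)-5-methyl-8-(propan-2-yl)-4,4a,5,6,7,8-hexahydronaphthalen-2(3H)-ylidene]ethylidene}cyclohexa-2,4-dien-1-one | CC(C)[C@@H]1CC[C@@H](C)[C@H]2CCC(=CC=C3C(=O)C=C(OC)C=C3OC)C=C12 | intermediate (not isolated)
13 | (2S,4a'R,5'R,8'S)-5,7-dimethoxy-5'-methyl-8'-(propan-2-yl)-4',4a',5',6',7',8'-hexahydro-3'H-spiro[chromene-2,2'-naphthalene] | CC(C)[C@@H]1CC[C@@H](C)[C@H]2CC[C@@]3(C=C12)C=Cc1c(OC)cc(OC)cc1O3 | intermediate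
14 | bromobenzene | Brc1ccccc1 | starting material
15 | (2S,4S,4a'R,5'R,8'S)-5,7-dimethoxy-5'-methyl-4-phenyl-8'-(propan-2-yl)-3',4',4a',5',6',7',8'-heptahydrospiro[chromane-2,2'-naphthalene] | CC(C)[C@@H]1CC[C@@H](C)[C@H]2CC[C@@]3(C=C12)C[C@@H](c1ccccc1)c1c(OC)cc(OC)cc1O3 | intermediate
16 | 6,8-dicarbaldehyde of 15 (Guajadial D di-O-methyl ether) | CC(C)[C@@H]1CC[C@@H](C)[C@H]2CC[C@@]3(C=C12)C[C@@H](c1ccccc1)c1c(OC)c(C=O)c(OC)c(C=O)c1O3 | intermediate
17 | Guajadial D, (2S,4S,4a'R,5'R,8'S)-5,7-dihydroxy-5'-methyl-4-phenyl-8'-(propan-2-yl)-3',4',4a',5',6',7',8'-heptahydrospiro[chromane-2,2'-naphthalene]-6,8-dicarbaldehyde | CC(C)[C@@H]1CC[C@@H](C)[C@H]2CC[C@@]3(C=C12)C[C@@H](c1ccccc1)c1c(O)c(C=O)c(O)c(C=O)c1O3 | target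

## Step count and least certain steps

Total: 11 steps. Longest linear sequence: 11 steps, from (R)-citronellal 1 to 17.

**Step 8 (key step).** Three things may go wrong.
- The ring-fusion configuration may erode, because the iminium ion of 10 can form a trienamine by loss of H4a', which is aligned with the diene.
- Carbon–carbon bond formation with a hindered, doubly vinylogous aldehyde may be slow, leaving time for that enolisation and for unproductive para addition.
- Facial selectivity at C2 may be incomplete if the preference for a pseudoaxial C–O bond is small.

The fallback reverses the polarity of the fragments and uses no amine. It sets out from enone 8. Bromomethylenation with Ph3PCH2Br·Br and NaN(SiMe3)2 would give (4aR,5R,8S)-2-(bromomethylidene)-5-methyl-8-(propan-2-yl)-octahydronaphthalene F1. Bromine–lithium exchange with t-BuLi at −78 °C and addition to the lithium phenoxide of commercial 2-hydroxy-4,6-dimethoxybenzaldehyde would give the ortho-hydroxybenzylic dienyl carbinol F2. Such electron-rich carbinols lose water on gentle warming in toluene over MgSO4 to the same quinone methide 12, which closes to 13, where the fallback rejoins the route.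

**Step 3.** The aluminium-bound zwitterion may not transfer a proton but undergo two successive 1,2-hydride shifts, which would give a β-alkylated enone with the isopropyl centre formed without control, or it may collapse to a cyclobutane. The fallback changes the way the cation is terminated. From 4, TiCl4 in CH2Cl2 at −78 °C would deliver chloride to the tertiary cation as soon as it forms and give (4aR,5R,8R,8aR)-8-(2-chloropropan-2-yl)-5-methyloctahydronaphthalen-2(1H)-one F3. Radical dechlorination with Bu3SnH and azobisisobutyronitrile in benzene at 80 °C leads straight to 6, so step 4 is not needed.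

**Step 5.** Silylation may not discriminate enough between the two α-methylene groups, and over-oxidation to a cross-conjugated dienone would end in aromatisation of ring B. The fallback from 6 is bromination with phenyltrimethylammonium tribromide in THF, which runs through the acid-equilibrated enol and gives the 1-bromo ketone F4 on the ring-fusion side. A regioisomeric bromide can be separated at this stage. Dehydrobromination with Li2CO3 and LiBr in DMF at 120 °C returns to 8.

**Step 9.** Hydrocupration of this cis-disubstituted vinylarene may be slow because of the quaternary neighbour and the ortho methoxy group. Zerovalent palladium may insert into the tertiary allylic aryl ether. The ligand may not override whatever bias the substrate has. The fallback separates the two metal-mediated events. From 13, CuCl/NaOt-Bu/(S)-DTBM-SEGPHOS-catalysed Markovnikov hydroboration with pinacolborane would give the benzylic pinacol boronate F5, which can be purified and its configuration checked. A stereoretentive Suzuki–Miyaura coupling with iodobenzene (Pd2(dba)3, PPh3, Ag2O, dimethoxyethane, 85 °C) then gives 15. If hydrocupration itself is the failing event, the cycloaddition described under step 11 bypasses this step as well.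

**Step 11 (and, for the same reason, step 10).** TiCl4 or BCl3 may ionise the tertiary allylic O1–C2 bond, especially once a formyl group ortho to O1 can chelate the Lewis acid. This would lead to epimerisation at C2, chloride capture or elimination to a triene. The fallback avoids protecting groups and Lewis acids altogether. From enone 8, Wittig methylenation (Ph3PCH3Br, KOt-Bu, THF) would give the exocyclic diene (4aR,5R,8S)-5-methyl-2-methylidene-8-(propan-2-yl)-octahydronaphthalene F6. Heating F6 with benzaldehyde and 2,4,6-trihydroxybenzene-1,3-dicarbaldehyde generates the phenyl-substituted ortho-quinone methide in situ, and its hetero-Diels–Alder addition to the exocyclic methylene gives 17 directly. This three-component reaction is established for related diformylphloroglucinol meroterpenoids. It is shorter but leaves both C2 and C4 to the intrinsic selectivity of the cycloaddition.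

## Further compounds

F1 | step 8 | (4aR,5R,8S)-2-(bromomethylidene)-5-methyl-8-(propan-2-yl)-2,3,4,4a,5,6,7,8-octahydronaphthalene (E/Z mixture) | CC(C)[C@@H]1CC[C@@H](C)[C@H]2CCC(=CBr)C=C12
F2 | step 8 | 2-{1-hydroxy-2-[(4aR,5R,8S)-5-methyl-8-(propan-2-yl)-4,4a,5,6,7,8-hexahydronaphthalen-2(3H)-ylidene]ethyl}-3,5-dimethoxyphenol (mixture at the carbinol carbon) | CC(C)[C@@H]1CC[C@@H](C)[C@H]2CCC(=CC(O)c3c(O)cc(OC)cc3OC)C=C12
F3 | step 3 | (4aR,5R,8R,8aR)-8-(2-chloropropan-2-yl)-5-methyloctahydronaphthalen-2(1H)-one | CC(C)(Cl)[C@@H]1CC[C@@H](C)[C@H]2CCC(=O)C[C@@H]12
F4 | step 5 | 1-bromo derivative of 6, (4aR,5R,8S,8aS)-1-bromo-5-methyl-8-(propan-2-yl)octahydronaphthalen-2(1H)-one | CC(C)[C@@H]1CC[C@@H](C)[C@H]2CCC(=O)C(Br)[C@@H]12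
F5 | step 9 | 4-(4,4,5,5-tetramethyl-1,3,2-dioxaborolan-2-yl) analogue of 15, boron on the face that phenyl occupies in 15 | CC(C)[C@@H]1CC[C@@H](C)[C@H]2CC[C@@]3(C=C12)C[C@@H](B1OC(C)(C)C(C)(C)O1)c1c(OC)cc(OC)cc1O3
F6 | step 11 | (4aR,5R,8S)-5-methyl-2-methylidene-8-(propan-2-yl)-2,3,4,4a,5,6,7,8-octahydronaphthalene | CC(C)[C@@H]1CC[C@@H](C)[C@H]2CCC(=C)C=C12
A1 | alternative 1 | 6-ethynyl-1-(2-hydroxy-4,6-dimethoxyphenyl)-7,11-dimethyl-1-phenyldodec-10-en-3-one, configured as in the target | CC(C)=CCC[C@@H](C)[C@H](C#C)CCC(=O)C[C@@H](c1ccccc1)c1c(O)cc(OC)cc1OC
A2 | alternative 1 | chloro-isopropyl spirochroman dimethyl ether (15 with a 2-chloropropan-2-yl group in place of isopropyl) | CC(C)(Cl)[C@@H]1CC[C@@H](C)[C@H]2CC[C@@]3(C=C12)C[C@@H](c1ccccc1)c1c(OC)cc(OC)cc1O3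
A3 | alternative 2 | (2S)-2-(2-{[(5R,8S)-1-hydroxy-5-methyl-8-(propan-2-yl)-5,6,7,8-tetrahydronaphthalen-2-yl]oxy}-4,6-dimethoxyphenyl)-2-phenylethyl methanesulfonate | CC(C)[C@@H]1CC[C@@H](C)c2ccc(Oc3cc(OC)cc(OC)c3[C@@H](COS(C)(=O)=O)c3ccccc3)c(O)c12
A4 | alternative 2 | spiro cyclohexa-2,4-dienone | CC(C)[C@@H]1CC[C@@H](C)C2=C1C(=O)[C@]1(C=C2)C[C@@H](c2ccccc2)c2c(OC)cc(OC)cc2O1
A5 | alternative 3 | 4-hydroxy-2,6-dimethoxy-5-{(1S)-2-[(4aR,5R,8S,8aS)-5-methyl-8-(propan-2-yl)-3,4,4a,5,6,7,8,8a-octahydronaphthalen-2-yl]-1-phenylethyl}benzene-1,3-dicarbaldehyde | CC(C)[C@@H]1CC[C@@H](C)[C@H]2CCC(C[C@@H](c3ccccc3)c3c(OC)c(C=O)c(OC)c(C=O)c3O)=C[C@@H]12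
A6 | alternative 3 | Guajadial D di-O-methyl ether (identical with 16) | CC(C)[C@@H]1CC[C@@H](C)[C@H]2CC[C@@]3(C=C12)C[C@@H](c1ccccc1)c1c(OC)c(C=O)c(OC)c(C=O)c1O3
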